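Assumption: the SMILES fixes only C3 (S) and leaves the hindered C5–C1' biaryl axis undefined, so both rotamers about this axis (atropo-diastereomers if the axis is configurationally stable) are taken as the target and no axial control is built into the route.

## The problem

- Target 17 is a 1,2,3,4-tetrahydroisoquinoline with methoxy groups at C6 and C8, a methyl-bearing stereocentre at C3 (S), an unsubstituted C1 methylene and a free N–H. It is joined through C5 to C1' of a 4',5'-dimethoxy-7'-methylnaphthalene.
- The hardest bond is C5–C1'. It is flanked by the C6 methoxy group, the C4 methylene and the peri C8'–H, and both rings are electron-rich. Each ring also offers a wrong site: C7 on the isoquinoline, and on the naphthalene the position para to the other methoxy group, in the ring that carries the methyl group.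
- C3 is the only stereocentre and nothing in the molecule can relay chirality to it. It is best bought from the chiral pool; as a non-epimerisable secondary alkyl carbon it should survive all later steps.
- The C5–C1' axis is a further stereogenic element that C3 is too remote to control.
- Because C1 carries no substituent, it can come from a one-carbon aldehyde in a Pictet–Spengler closure onto a symmetric 3,5-dimethoxyphenyl ring.
- Sensitive points are the secondary amine and the benzylic C1–H bonds next to it (oxidation), the electron-rich arenes (over-oxidation) and the four aryl methyl ethers (strong Lewis acids).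
- The feature that makes the key step possible: C1' is para to the oxygen on C4' within the methyl-free naphthalene ring (C1'–C4', C4a', C8a'). A naphthalen-1-ol with a free para position therefore becomes electrophilic at exactly this carbon on two-electron oxidation. C5 of the isoquinoline benzene ring is ortho to the C6 methoxy and para to the C8 methoxy group, and is its most nucleophilic C–H.

## Retrosynthesis

**17 back to 15 (N–S and O–CH3 bonds).** The tosyl group on nitrogen and the methyl group on the C4' oxygen are removed from the plan last. The sulfonyl group comes with the purchased aziridine, activates the Pictet–Spengler step and shields the amine during the oxidation, so no separate protection step is needed. The C4' oxygen is kept as a free hydroxyl until after the coupling because that hydroxyl is what makes C1' reactive. The forward steps (15 to 16 to 17) must alkylate oxygen only, which is secured because 15 has no N–H, and must cleave N–S without reducing the naphthalene.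

**15 back to 6 and 12 (the C5–C1' bond, key disconnection).** The biaryl bond is cut so that both fragments carry only hydrogen at the bond site: tetrahydroisoquinoline 6 (C5–H) and naphthol 12 (C4–H, para to the hydroxyl). The neighbouring options are a cut with halide and boron on the two carbons, or a cut inside the naphthalene ring to build it around a preformed aryl–carbon bond. Both need several extra operations per fragment. This cut divides a C31 intermediate into a C19 and a C12 piece, each two or three steps from purchasable compounds. The forward reaction must oxidise only the naphthol, join C4 of 12 (not C2) to C5 of 6 (not C7), favour cross- over homo-coupling, and stop before the product is oxidised further.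

**6 back to 4, then to 1 and 2 (C1–C8a, C1–N and aryl–CH2 bonds).** The heterocycle is opened at C1, which is supplied as a one-carbon aldehyde reagent in step 2. In sulfonamide 4 the two ring positions ortho to the side chain are equivalent, so the closure can give only the 6,8-dimethoxy pattern. Sulfonamide 4 is cut at the aryl–CH2 bond into aryl bromide 1 and aziridine 2. This takes C3 from the L-alanine pool instead of creating it by asymmetric reduction or amination. The forward ring opening must occur at the unsubstituted aziridine carbon only.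

**12 back to 10, 9 and 7 (aromatisation, O–CH3, C8–O).** Naphthol 12 is traced to tetralone 10. In the tetralone the two peri oxygens differ in kind, one a ketone and one a phenol ether. The monomethyl pattern is therefore set without a selective methylation of a naphthalene-1,8-diol. Tetralone 10 comes from phenol 9 by methylation, and 9 from purchasable tetralone 7 by ketone-directed C–H hydroxylation. C8 is the only C–H ortho to the carbonyl-bearing carbon, so only one regioisomer can form. The forward dehydrogenation of 10 must stop at the naphthol.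

## Roads not taken

**Alternative 1: Suzuki–Miyaura coupling (the most obvious route).** The same C5–C1' bond is cut into the 5-iodide A1 (from 6) and the naphthylboronic acid A2 (from 12 by bromination, methylation and borylation). The forward key step is a palladium-catalysed coupling that forms a biaryl with three ortho substituents. It needs four extra operations to place halogen and boron, and uses an electron-rich, hindered boronic acid that is prone to protodeboronation. It gives no more control of the axis than the chosen plan. The chosen plan uses the innate polarity of the two rings and forms the bond in one operation from two C–H bonds.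

**Alternative 2: carbonyl addition and late aromatisation.** The bond is cut with the naphthalene ring at the quinone oxidation level. Halogen–lithium exchange on A1 is followed by 1,2-addition to the carbonyl of quinone A3 that is remote from the methoxy group, which gives quinol A4. Reductive aromatisation of A4 (Zn, AcOH) would then give 15. The hindered bond is formed as an easy carbonyl addition. However, A3 is not purchasable and needs its own multistep synthesis, and A1 is still required. Electron transfer and conjugate addition compete with 1,2-addition to a quinone, and two steps replace one.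

**Alternative 3: heterocycle last, by single-atom insertion.** The pyridine ring is made at the end by nitrogen insertion into the C2=C3 bond of indene A5 to give isoquinoline A6. Enantioselective hydrogenation of the nitrogen ring of A6 would then set C3 and give 17. This leaves the biaryl problem untouched, since A5 must already contain the C–C axis. It also replaces a purchased stereocentre with an asymmetric hydrogenation of a 3-alkylisoquinoline, in competition with reduction of the naphthalene. The chosen plan buys C3 and spends its one risky step on the biaryl bond.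

Key step: step 6

## Route

Step 1
Reactants: 1 1-bromo-3,5-dimethoxybenzene; 2 (S)-2-methyl-1-tosylaziridine
Product: 4 N-[(2S)-1-(3,5-dimethoxyphenyl)propan-2-yl]-4-methylbenzenesulfonamide, via Grignard reagent 3 (not isolated)
Conditions: Mg, THF, reflux; then 2, CuI (10 mol %), THF, −30 °C to rt; aq. NH4Cl
Reagents that add atoms: none
Why: Copper-catalysed SN2 ring opening of an N-sulfonylaziridine by an aryl Grignard reagent at the unsubstituted CH2; the stereocentre of 2 is not touched and becomes C3 (S) of the target.

Step 2
Reactants: 4 N-[(2S)-1-(3,5-dimethoxyphenyl)propan-2-yl]-4-methylbenzenesulfonamide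
Product: 6 (3S)-6,8-dimethoxy-3-methyl-2-tosyl-1,2,3,4-tetrahydroisoquinoline, via N-sulfonyliminium ion 5 (not isolated)
Conditions: (CH2O)n (1.1 equiv), CF3CO2H, CH2Cl2, 0 °C to rt
Reagents that add atoms: paraformaldehyde (formaldehyde), C=O
Why: N-sulfonyl Pictet–Spengler cyclisation; iminium ion 5 is attacked by the ring carbon ortho to the side chain (para to one methoxy, ortho to the other), and since both such carbons are equivalent only the 6,8-dimethoxy isomer can form; C3 is not involved.

Step 3
Reactants: 7 6-methyl-3,4-dihydronaphthalen-1(2H)-one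
Product: 9 8-hydroxy-6-methyl-3,4-dihydronaphthalen-1(2H)-one, via aryl trifluoroacetate 8 (not isolated)
Conditions: Pd(OCOCF3)2 (10 mol %), K2S2O8, CF3CO2H/(CF3CO)2O, 50 °C; then H2O
Reagents that add atoms: trifluoroacetic acid, OC(=O)C(F)(F)F (supplies the oxygen atom)
Why: Ketone-directed ortho C–H oxygenation by divalent palladium (cyclopalladation through the carbonyl oxygen, oxidation by persulfate, C–O reductive elimination, hydrolysis of ester 8 on work-up); C8 is the only C–H ortho to the carbonyl-bearing carbon.

Step 4
Reactants: 9 8-hydroxy-6-methyl-3,4-dihydronaphthalen-1(2H)-one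
Product: 10 8-methoxy-6-methyl-3,4-dihydronaphthalen-1(2H)-one
Conditions: MeI, K2CO3, DMF, 50 °C
Reagents that add atoms: iodomethane, CI
Why: Williamson O-methylation of the chelated phenol; the weak base should not enolise the ketone enough for C-methylation to compete.

Step 5
Reactants: 10 8-methoxy-6-methyl-3,4-dihydronaphthalen-1(2H)-one
Product: 12 8-methoxy-6-methylnaphthalen-1-ol, via enone tautomer 11 (not isolated)
Conditions: Pd(OCOCF3)2 (5 mol %), 2-(dimethylamino)pyridine (10 mol %), TsOH (20 mol %), O2 (1 atm), DMSO, 80 °C
Reagents that add atoms: none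
Why: Palladium-catalysed aerobic dehydrogenation of a cyclohexanone to a phenol (palladium enolate, β-hydride elimination to enone 11, tautomerisation driven by aromatisation); the former ketone oxygen becomes the one free hydroxyl of the naphthalene.

Step 6
Reactants: 6 (3S)-6,8-dimethoxy-3-methyl-2-tosyl-1,2,3,4-tetrahydroisoquinoline; 12 8-methoxy-6-methylnaphthalen-1-ol
Product: 15 4-[(3S)-6,8-dimethoxy-3-methyl-2-tosyl-1,2,3,4-tetrahydroisoquinolin-5-yl]-8-methoxy-6-methylnaphthalen-1-ol, via aryloxyiodane 13 (not isolated), via dienone tautomer 14 (not isolated)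
Conditions: PhI(OAc)2 (1.0 equiv, slow addition), 6 (2.5 equiv), (CF3)2CHOH/CH2Cl2, −20 to 0 °C
Reagents that add atoms: none
Why: Oxidative para C–H arylation of a phenol by trivalent iodine in a fluoroalcohol; the closest known reaction type is the PhI(OAc)2-mediated para cross-coupling of phenols with electron-rich arenes. Ligand exchange at iodine gives aryloxyiodane 13, and departure of PhI makes the oxygen-bearing naphthalene ring an oxocarbenium-type electrophile with its largest coefficient at C4, para to oxygen. C5–H of 6 attacks C4 in an electrophilic aromatic substitution to give dienone 14, which tautomerises to naphthol 15; no ring is closed. Only 12 is oxidised because only it has a free hydroxyl for ligand exchange, and para attack is preferred over ortho because C2 lies next to the bulky O–I(Ph) group. On 6, C5 is preferred over C7 because C5 is ortho/para-activated while C7 is only ortho-activated and flanked by two methoxy groups, in line with the behaviour of 6,8-dialkoxytetrahydroisoquinolines in electrophilic halogenation. Cross-coupling should be favoured over homo-coupling by hydrogen bonding of the fluoroalcohol to 12, the excess of 6 and slow addition of the oxidant. The only new stereogenic element is the C5–C1' axis; C3 is too remote to control it, so both rotamers are expected, and the sp3 carbon of 14 disappears on tautomerisation.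

Step 7
Reactants: 15 4-[(3S)-6,8-dimethoxy-3-methyl-2-tosyl-1,2,3,4-tetrahydroisoquinolin-5-yl]-8-methoxy-6-methylnaphthalen-1-ol
Product: 16 (3S)-5-(4,5-dimethoxy-7-methylnaphthalen-1-yl)-6,8-dimethoxy-3-methyl-2-tosyl-1,2,3,4-tetrahydroisoquinoline
Conditions: MeI, K2CO3, DMF, rt
Reagents that add atoms: iodomethane, CI
Why: Williamson methylation of the naphthol; the sulfonamide has no N–H, so only oxygen can be alkylated.

Step 8
Reactants: 16 (3S)-5-(4,5-dimethoxy-7-methylnaphthalen-1-yl)-6,8-dimethoxy-3-methyl-2-tosyl-1,2,3,4-tetrahydroisoquinoline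
Product: 17 (3S)-5-(4,5-dimethoxy-7-methylnaphthalen-1-yl)-6,8-dimethoxy-3-methyl-1,2,3,4-tetrahydroisoquinoline
Conditions: NaC10H8 (sodium naphthalenide), DME, −78 °C; then MeOH, H2O
Reagents that add atoms: none
Why: Single-electron reductive cleavage of the N–S bond of an arenesulfonamide by an arene radical anion, run cold and without a proton source so that the dimethoxynaphthalene is not reduced; C3 is not affected.

## Compound list

1 | 1-bromo-3,5-dimethoxybenzene | COc1cc(Br)cc(OC)c1 | starting material
2 | (S)-2-methyl-1-tosylaziridine | C[C@H]1CN1S(=O)(=O)c1ccc(C)cc1 | starting material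
3 | (3,5-dimethoxyphenyl)magnesium bromide | COc1cc(OC)cc([Mg]Br)c1 | intermediate
4 | N-[(2S)-1-(3,5-dimethoxyphenyl)propan-2-yl]-4-methylbenzenesulfonamide | COc1cc(C[C@H](C)NS(=O)(=O)c2ccc(C)cc2)cc(OC)c1 | intermediate
5 | N-[(2S)-1-(3,5-dimethoxyphenyl)propan-2-yl]-N-tosylmethaniminium trifluoroacetate | COc1cc(C[C@H](C)[N+](=C)S(=O)(=O)c2ccc(C)cc2)cc(OC)c1.[O-]C(=O)C(F)(F)F | intermediate
6 | (3S)-6,8-dimethoxy-3-methyl-2-tosyl-1,2,3,4-tetrahydroisoquinoline | COc1cc(OC)cc2c1CN([C@@H](C)C2)S(=O)(=O)c1ccc(C)cc1 | intermediate
7 | 6-methyl-3,4-dihydronaphthalen-1(2H)-one | O=C1CCCc2cc(C)ccc12 | starting material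
8 | 3-methyl-8-oxo-5,6,7,8-tetrahydronaphthalen-1-yl trifluoroacetate | O=C1CCCc2cc(C)cc(OC(=O)C(F)(F)F)c12 | intermediate
9 | 8-hydroxy-6-methyl-3,4-dihydronaphthalen-1(2H)-one | O=C1CCCc2cc(C)cc(O)c12 | intermediate
10 | 8-methoxy-6-methyl-3,4-dihydronaphthalen-1(2H)-one | COc1cc(C)cc2CCCC(=O)c12 | intermediate
11 | 8-methoxy-6-methylnaphthalen-1(4H)-one | COc1cc(C)cc2CC=CC(=O)c12 | intermediate
12 | 8-methoxy-6-methylnaphthalen-1-ol | COc1cc(C)cc2cccc(O)c12 | intermediate
13 | acetoxy[(8-methoxy-6-methylnaphthalen-1-yl)oxy](phenyl)-λ3-iodane | CC(=O)OI(Oc1cccc2cc(C)cc(OC)c12)c1ccccc1 | intermediate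
14 | 4-[(3S)-6,8-dimethoxy-3-methyl-2-tosyl-1,2,3,4-tetrahydroisoquinolin-5-yl]-8-methoxy-6-methylnaphthalen-1(4H)-one | COc1cc(OC)c(C3C=CC(=O)c4c(OC)cc(C)cc34)c2c1CN([C@@H](C)C2)S(=O)(=O)c1ccc(C)cc1 | intermediate
15 | 4-[(3S)-6,8-dimethoxy-3-methyl-2-tosyl-1,2,3,4-tetrahydroisoquinolin-5-yl]-8-methoxy-6-methylnaphthalen-1-ol | COc1cc(OC)c(-c3ccc(O)c4c(OC)cc(C)cc34)c2c1CN([C@@H](C)C2)S(=O)(=O)c1ccc(C)cc1 | intermediate
16 | (3S)-5-(4,5-dimethoxy-7-methylnaphthalen-1-yl)-6,8-dimethoxy-3-methyl-2-tosyl-1,2,3,4-tetrahydroisoquinoline | COc1cc(OC)c(-c3ccc(OC)c4c(OC)cc(C)cc34)c2c1CN([C@@H](C)C2)S(=O)(=O)c1ccc(C)cc1 | intermediate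
17 | (3S)-5-(4,5-dimethoxy-7-methylnaphthalen-1-yl)-6,8-dimethoxy-3-methyl-1,2,3,4-tetrahydroisoquinoline | COc1cc(OC)c(-c2ccc(OC)c3c(OC)cc(C)cc23)c2c1CN[C@@H](C)C2 | target

## Step count and least certain steps

Total: 8 steps. Longest linear sequence: 6 steps (steps 3, 4, 5, 6, 7, 8 from 7). The other branch has 5 steps (steps 1, 2, 6, 7, 8 from 1 and 2).

**Step 6 (key step).** The most likely failures are homo-coupling of the naphthol with its own oxidised form and further oxidation of the product. The product is a more electron-rich naphthol with a blocked para position. Attack through C7 of 6 is a lesser concern. Fallback by known chemistry, setting out from 6 and 12 and rejoining at 16: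
- 6 is brominated at C5 (NBS, MeCN, 0 °C) to (3S)-5-bromo-6,8-dimethoxy-3-methyl-2-tosyl-1,2,3,4-tetrahydroisoquinoline F1.
- 12 is brominated para to the hydroxyl (NBS, MeCN, −20 °C) to 4-bromo-8-methoxy-6-methylnaphthalen-1-ol F2.
- F2 is methylated (MeI, K2CO3) to 1-bromo-4,5-dimethoxy-7-methylnaphthalene F3.
- F3 is converted by Miyaura borylation (bis(pinacolato)diboron, KOAc, PdCl2(dppf), dioxane, 90 °C) into 2-(4,5-dimethoxy-7-methylnaphthalen-1-yl)-4,4,5,5-tetramethyl-1,3,2-dioxaborolane F4.
- Suzuki–Miyaura coupling of F1 with F4 (Pd(OAc)2, SPhos, K3PO4, toluene/H2O, 100 °C) should give 16 directly.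

**Step 3.** The ketone is a weak ligand, so turnover may be low. Persulfate may instead oxidise the enolisable α-position or the benzylic methyl group. Fallback from 7, rejoining at 9, uses a nitrogen directing group in place of the ketone:
- 7 is condensed with MeONH2·HCl (pyridine, EtOH) to (E)-6-methyl-3,4-dihydronaphthalen-1(2H)-one O-methyl oxime F5.
- Oxime-directed ortho acetoxylation (Pd(OAc)2, PhI(OAc)2, AcOH/Ac2O, 100 °C) gives (E)-8-(methoxyimino)-3-methyl-5,6,7,8-tetrahydronaphthalen-1-yl acetate F6.
- Hydrolysis of both the acetate and the oxime ether (6 M HCl, dioxane, reflux) returns 9.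

**Step 5.** The electron-rich naphthol may be oxidised further under O2 and palladium (oxidative dimerisation), or the peri methoxy ketone may bind and slow the catalyst. Fallback from 10, rejoining at 12, is a polar halogenation–elimination:
- α-Bromination (CuBr2, EtOAc/CHCl3, reflux) gives 2-bromo-8-methoxy-6-methyl-3,4-dihydronaphthalen-1(2H)-one F7.
- Dehydrobromination and tautomerisation (LiBr, Li2CO3, DMF, 120 °C) give 12.

**Step 8.** Electron transfer to the dimethoxynaphthalene may compete with N–S cleavage and lead to partial ring reduction on quench. Fallback from 6, rejoining at 17, moves the desulfonylation to a stage where no naphthalene is present: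
- 6 is cleaved (NaC10H8, DME, −78 °C) to (3S)-6,8-dimethoxy-3-methyl-1,2,3,4-tetrahydroisoquinoline F8.
- F8 is protected (Boc2O, Et3N, CH2Cl2) as tert-butyl (3S)-6,8-dimethoxy-3-methyl-3,4-dihydroisoquinoline-2(1H)-carboxylate F9.
- F9 is coupled with 12 under the conditions of step 6 to give tert-butyl (3S)-5-(4-hydroxy-5-methoxy-7-methylnaphthalen-1-yl)-6,8-dimethoxy-3-methyl-3,4-dihydroisoquinoline-2(1H)-carboxylate F10.
- F10 is methylated (MeI, K2CO3, DMF) to tert-butyl (3S)-5-(4,5-dimethoxy-7-methylnaphthalen-1-yl)-6,8-dimethoxy-3-methyl-3,4-dihydroisoquinoline-2(1H)-carboxylate F11.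
- Acid cleavage of the carbamate (CF3CO2H, CH2Cl2, 0 °C) gives 17.

## Further compounds

F1 | step 6 | (3S)-5-bromo-6,8-dimethoxy-3-methyl-2-tosyl-1,2,3,4-tetrahydroisoquinoline | COc1cc(OC)c(Br)c2c1CN([C@@H](C)C2)S(=O)(=O)c1ccc(C)cc1
F2 | step 6 | 4-bromo-8-methoxy-6-methylnaphthalen-1-ol | COc1cc(C)cc2c(Br)ccc(O)c12
F3 | step 6 | 1-bromo-4,5-dimethoxy-7-methylnaphthalene | COc1cc(C)cc2c(Br)ccc(OC)c12
F4 | step 6 | 2-(4,5-dimethoxy-7-methylnaphthalen-1-yl)-4,4,5,5-tetramethyl-1,3,2-dioxaborolane | COc1cc(C)cc2c(B3OC(C)(C)C(C)(C)O3)ccc(OC)c12
F5 | step 3 | (E)-6-methyl-3,4-dihydronaphthalen-1(2H)-one O-methyl oxime | CO/N=C1\CCCc2cc(C)ccc12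
F6 | step 3 | (E)-8-(methoxyimino)-3-methyl-5,6,7,8-tetrahydronaphthalen-1-yl acetate | CO/N=C1\CCCc2cc(C)cc(OC(C)=O)c12
F7 | step 5 | 2-bromo-8-methoxy-6-methyl-3,4-dihydronaphthalen-1(2H)-one | COc1cc(C)cc2CCC(Br)C(=O)c12
F8 | step 8 | (3S)-6,8-dimethoxy-3-methyl-1,2,3,4-tetrahydroisoquinoline | COc1cc(OC)cc2c1CN[C@@H](C)C2
F9 | step 8 | tert-butyl (3S)-6,8-dimethoxy-3-methyl-3,4-dihydroisoquinoline-2(1H)-carboxylate | COc1cc(OC)cc2c1CN([C@@H](C)C2)C(=O)OC(C)(C)C
F10 | step 8 | tert-butyl (3S)-5-(4-hydroxy-5-methoxy-7-methylnaphthalen-1-yl)-6,8-dimethoxy-3-methyl-3,4-dihydroisoquinoline-2(1H)-carboxylate | COc1cc(OC)c(-c3ccc(O)c4c(OC)cc(C)cc34)c2c1CN([C@@H](C)C2)C(=O)OC(C)(C)C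
F11 | step 8 | tert-butyl (3S)-5-(4,5-dimethoxy-7-methylnaphthalen-1-yl)-6,8-dimethoxy-3-methyl-3,4-dihydroisoquinoline-2(1H)-carboxylate | COc1cc(OC)c(-c3ccc(OC)c4c(OC)cc(C)cc34)c2c1CN([C@@H](C)C2)C(=O)OC(C)(C)C
A1 | alternative 1 | (3S)-5-iodo-6,8-dimethoxy-3-methyl-2-tosyl-1,2,3,4-tetrahydroisoquinoline | COc1cc(OC)c(I)c2c1CN([C@@H](C)C2)S(=O)(=O)c1ccc(C)cc1
A2 | alternative 1 | (4,5-dimethoxy-7-methylnaphthalen-1-yl)boronic acid | COc1cc(C)cc2c(B(O)O)ccc(OC)c12
A3 | alternative 2 | 5-methoxy-7-methylnaphthalene-1,4-dione | COc1cc(C)cc2C(=O)C=CC(=O)c12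
A4 | alternative 2 | 4-[(3S)-6,8-dimethoxy-3-methyl-2-tosyl-1,2,3,4-tetrahydroisoquinolin-5-yl]-4-hydroxy-8-methoxy-6-methylnaphthalen-1(4H)-one | COc1cc(OC)c(C3(O)C=CC(=O)c4c(OC)cc(C)cc34)c2c1CN([C@@H](C)C2)S(=O)(=O)c1ccc(C)cc1
A5 | alternative 3 | 7-(4,5-dimethoxy-7-methylnaphthalen-1-yl)-4,6-dimethoxy-2-methyl-1H-indene | COc1cc(OC)c(-c2ccc(OC)c3c(OC)cc(C)cc23)c2CC(C)=Cc12
A6 | alternative 3 | 5-(4,5-dimethoxy-7-methylnaphthalen-1-yl)-6,8-dimethoxy-3-methylisoquinoline | COc1cc(OC)c(-c2ccc(OC)c3c(OC)cc(C)cc23)c2cc(C)ncc12
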